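**Plan**

1. Feature: number the carbocycle C1(OMe)=C2(Ar)–C3(spiro)–C4(OMe)(Ar)–C5(=O), with the oxirane CH2 as C6. The C3 oxygen and the C4 methoxy group sit trans on neighbouring carbons beside the enone, which is the 4-hydroxy-5-methoxycyclopent-2-enone array a 4-pyranone gives on irradiation in methanol.
2. Cuts: first the oxirane O–C6 bond (back to a C3 carbinol with a CH2Cl arm). Then, together, the ring bond C2–C3 and the C4–OMe bond (back to a fully substituted 4-pyranone plus methanol). Then the two aryl–pyranone bonds, C–Cl, two C–Br and O–Me (back to kojic acid and 4-hydroxyphenylboronic acid).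
3. Forward: the pyranone ring is present from the start and is decorated (Br, OMe, Br, two aryl groups, Cl); the carbocycle arises by photochemical ring contraction; the spiro-oxirane closes last.
4. Stereochemistry: the trans C3–O/C4–OMe relationship comes from methanol adding anti to the fused oxirane of the photogenerated zwitterion. The single enantiomer comes from chiral chromatography of the racemic chlorohydrin; oxirane closure touches neither centre.

Key step: step 6

Remark: the photochemical step is not enantioselective, so the wanted enantiomer is taken by chromatography; its absolute configuration would be assigned by anomalous-dispersion X-ray diffraction of the chlorine-containing chlorohydrin. Pyranone locants used below: O1, C2 (CH2X), C3 (aryl), C4 (C=O), C5 (OMe), C6 (aryl).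

**Route**

Step 1
Reactants: 1 kojic acid (5-hydroxy-2-(hydroxymethyl)-4H-pyran-4-one)
Product: 2 6-bromo-5-hydroxy-2-(hydroxymethyl)-4H-pyran-4-one
Conditions: NBS (1.05 equiv), DMF, 0 °C to rt, dark
Reagents that add atoms: N-bromosuccinimide, O=C1CCC(=O)N1Br
Why: electrophilic bromination of the enolic 3-hydroxy-4-pyranone should go to the free position ortho to the hydroxyl (C6), as in phenol ortho-bromination, while C3 is not conjugated with the enol and stays untouched.

Step 2
Reactants: 2 6-bromo-5-hydroxy-2-(hydroxymethyl)-4H-pyran-4-one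
Product: 3 6-bromo-2-(hydroxymethyl)-5-methoxy-4H-pyran-4-one
Conditions: MeI, K2CO3, acetone, 40 °C
Reagents that add atoms: iodomethane, CI
Why: Williamson O-alkylation in which carbonate deprotonates only the acidic enolic hydroxyl, so the primary alcohol should not be methylated.

Step 3
Reactants: 3 6-bromo-2-(hydroxymethyl)-5-methoxy-4H-pyran-4-one
Product: 4 3,6-dibromo-2-(hydroxymethyl)-5-methoxy-4H-pyran-4-one
Conditions: Br2, NaOAc, AcOH, rt to 50 °C
Reagents that add atoms: bromine, BrBr
Why: electrophilic α-bromination of a 4-pyranone at C3, the β-carbon of the ring enol ether O1–C2=C3 and the only ring C–H left, should proceed by bromine attack and acetate-assisted loss of the proton, with the primary alcohol inert to bromine in buffered acetic acid.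

Step 4
Reactants: 4 3,6-dibromo-2-(hydroxymethyl)-5-methoxy-4H-pyran-4-one; 5 4-hydroxyphenylboronic acid
Product: 7 2-(hydroxymethyl)-3,6-bis(4-hydroxyphenyl)-5-methoxy-4H-pyran-4-one, via 3-bromo-6-aryl monocoupled pyranone 6 (not isolated)
Conditions: 5 (2.6 equiv), Pd(PPh3)4 (5 mol %), K2CO3, 1,4-dioxane/H2O (4:1), degassed, 85 °C
Reagents that add atoms: 4-hydroxyphenylboronic acid (5), OB(O)c1ccc(O)cc1
Why: double Suzuki–Miyaura coupling in which zerovalent palladium should insert first into the vinylogous acyl bromide at C6 and then into the α-bromo enone bond at C3, both bond types being established coupling partners, and in which the free phenol and primary alcohol are tolerated under aqueous carbonate.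

Step 5
Reactants: 7 2-(hydroxymethyl)-3,6-bis(4-hydroxyphenyl)-5-methoxy-4H-pyran-4-one
Product: 9 2-(chloromethyl)-3,6-bis(4-hydroxyphenyl)-5-methoxy-4H-pyran-4-one, via alkyl chlorosulfite 8 (not isolated)
Conditions: SOCl2 (3 equiv), MeCN, 0 °C to rt
Reagents that add atoms: thionyl chloride, O=S(Cl)Cl
Why: deoxychlorination through the chlorosulfite, which collapses to the primary chloride with loss of SO2; without added base the phenols should stay free, as the enolic hydroxyl does when kojic acid itself is chlorinated this way.

Step 6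
Reactants: 9 2-(chloromethyl)-3,6-bis(4-hydroxyphenyl)-5-methoxy-4H-pyran-4-one; 10 methanol
Product: 13 racemic trans-chlorohydrin rac-(4S,5R)-4-(chloromethyl)-4-hydroxy-3,5-bis(4-hydroxyphenyl)-2,5-dimethoxycyclopent-2-en-1-one, via epoxy-oxyallyl zwitterion 11 (not isolated), via epoxy enol methanol adduct 12 (not isolated)
Conditions: hν (Pyrex-filtered medium-pressure Hg lamp, λ > 300 nm), degassed MeOH (about 2 mM), 0 °C
Reagents that add atoms: methanol (10), CO
Why: Excitation of the cross-conjugated pyranone should trigger an excited-state disrotatory 4π electrocyclisation that bonds C2 to C6, the two carbons flanking the ring oxygen; this is the mode by which the five-membered carbocycle closes, and it leaves the former ring oxygen as a cis-fused oxirane on the oxyallyl zwitterion 11. Methanol is expected to add to the aryl-bearing terminus (C3) of the oxyallyl cation on the face away from the oxirane to give 12, whose enol(ate) then opens the oxirane at C6 by β-elimination and so releases the 2-methoxy enone and the tertiary carbinol on the chloromethyl carbon. The closest known reaction is the photoisomerisation of 4-pyranones in hydroxylic solvents to trans-4-hydroxy-5-alkoxycyclopent-2-enones through the same oxirane-fused zwitterion. Both stereocentres arise here: the carbinol carbon keeps the oxirane oxygen and the neighbouring carbon takes up methanol anti to it, so the trans relationship is controlled by the fused oxirane, while nothing controls the absolute sense and the racemate results. The step needs capture at the aryl terminus instead of the methoxy terminus; the free para-hydroxyl group of the C3 aryl ring is relied on for this, since it delocalises the positive charge as an O-protonated quinone methide whose electrophilic carbon is C3, whereas attack at C5 would have to build a ketal on the carbon that already carries oxygen. Dilute, degassed solution and light above 300 nm are chosen to suppress pyranone dimerisation and to spare the C–Cl bond.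

Step 7
Reactants: 13 racemic trans-chlorohydrin
Product: 14 (4S,5R)-4-(chloromethyl)-4-hydroxy-3,5-bis(4-hydroxyphenyl)-2,5-dimethoxycyclopent-2-en-1-one
Conditions: preparative chiral SFC, amylose tris(3,5-dimethylphenylcarbamate) phase, CO2/MeOH, 35 °C
Reagents that add atoms: none
Why: resolution of enantiomers on a polysaccharide chiral stationary phase forms and breaks no bond, and both stereocentres are fully substituted and cannot epimerise during the separation.

Step 8
Reactants: 14 (4S,5R)-chlorohydrin
Product: 15 (3R,4R)-4,7-bis(4-hydroxyphenyl)-4,6-dimethoxy-1-oxaspiro[2.4]hept-6-en-5-one (target)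
Conditions: K2CO3 (3 equiv), MeOH, 0 °C; then aq. NH4Cl
Reagents that add atoms: none
Why: intramolecular Williamson etherification of the chlorohydrin (3-exo-tet), in which the tertiary alkoxide displaces chloride at the CH2 group and no bond at either stereocentre is broken, so the configuration of 14 should be carried into 15 (the carbinol descriptor changes from S to R only through the CIP priorities).

**Compound list**

1 | kojic acid, 5-hydroxy-2-(hydroxymethyl)-4H-pyran-4-one | OCc1cc(=O)c(O)co1 | starting material
2 | 6-bromo-5-hydroxy-2-(hydroxymethyl)-4H-pyran-4-one | OCc1cc(=O)c(O)c(Br)o1 | intermediate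
3 | 6-bromo-2-(hydroxymethyl)-5-methoxy-4H-pyran-4-one | COc1c(Br)oc(CO)cc1=O | intermediate
4 | 3,6-dibromo-2-(hydroxymethyl)-5-methoxy-4H-pyran-4-one | COc1c(Br)oc(CO)c(Br)c1=O | intermediate
5 | 4-hydroxyphenylboronic acid | OB(O)c1ccc(O)cc1 | starting material
6 | 3-bromo-2-(hydroxymethyl)-6-(4-hydroxyphenyl)-5-methoxy-4H-pyran-4-one (not isolated) | COc1c(-c2ccc(O)cc2)oc(CO)c(Br)c1=O | intermediate
7 | 2-(hydroxymethyl)-3,6-bis(4-hydroxyphenyl)-5-methoxy-4H-pyran-4-one | COc1c(-c2ccc(O)cc2)oc(CO)c(-c2ccc(O)cc2)c1=O | intermediate
8 | [3,6-bis(4-hydroxyphenyl)-5-methoxy-4-oxo-4H-pyran-2-yl]methyl chlorosulfite (not isolated) | COc1c(-c2ccc(O)cc2)oc(COS(=O)Cl)c(-c2ccc(O)cc2)c1=O | intermediate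
9 | 2-(chloromethyl)-3,6-bis(4-hydroxyphenyl)-5-methoxy-4H-pyran-4-one | COc1c(-c2ccc(O)cc2)oc(CCl)c(-c2ccc(O)cc2)c1=O | intermediate
10 | methanol | CO | starting material
11 | epoxy-oxyallyl zwitterion, 1-(chloromethyl)-2,5-bis(4-hydroxyphenyl)-4-methoxy-6-oxabicyclo[3.1.0]hex-3-en-2-ylium-3-olate (racemic, one enantiomer drawn, not isolated) | COC1=C([O-])[C+](c2ccc(O)cc2)[C@@]3(CCl)O[C@@]13c1ccc(O)cc1 | intermediate
12 | epoxy enol methanol adduct, 1-(chloromethyl)-2,5-bis(4-hydroxyphenyl)-2,4-dimethoxy-6-oxabicyclo[3.1.0]hex-3-en-3-ol with the 2-methoxy group anti to the oxirane (racemic, one enantiomer drawn, not isolated) | COC1=C(O)[C@@](OC)(c2ccc(O)cc2)[C@@]3(CCl)O[C@@]13c1ccc(O)cc1 | intermediate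
13 | rac-(4S,5R)-4-(chloromethyl)-4-hydroxy-3,5-bis(4-hydroxyphenyl)-2,5-dimethoxycyclopent-2-en-1-one (racemate, trans OH/OMe, wanted enantiomer drawn) | COC1=C(c2ccc(O)cc2)[C@@](O)(CCl)[C@](OC)(c2ccc(O)cc2)C1=O | intermediate
14 | (4S,5R)-4-(chloromethyl)-4-hydroxy-3,5-bis(4-hydroxyphenyl)-2,5-dimethoxycyclopent-2-en-1-one (single enantiomer) | COC1=C(c2ccc(O)cc2)[C@@](O)(CCl)[C@](OC)(c2ccc(O)cc2)C1=O | intermediate
15 | (3R,4R)-4,7-bis(4-hydroxyphenyl)-4,6-dimethoxy-1-oxaspiro[2.4]hept-6-en-5-one | COC1=C(c2ccc(O)cc2)[C@@]2(CO2)[C@](OC)(c2ccc(O)cc2)C1=O | target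

**Step count**

Total steps: 8. Longest linear sequence: 8 steps (kojic acid 1 to target 15).

**Steps most likely to fail**

1. Step 6. Methanol may be captured at the methoxy-bearing terminus of the oxyallyl cation (ketal formation). The oxirane may also open before capture, which would lose the anti control. Conversion may further suffer from charge-transfer deactivation by the phenol rings or homolysis of the C–Cl bond. The fallback sets out from 9 and comes back at 13. Cleavage of the methyl ether next to the carbonyl with BCl3 in CH2Cl2 (−78 to 0 °C) would give 2-(chloromethyl)-5-hydroxy-3,6-bis(4-hydroxyphenyl)-4H-pyran-4-one F1. Acetylation with Ac2O/pyridine would give 5-acetoxy-3,6-bis(4-acetoxyphenyl)-2-(chloromethyl)-4H-pyran-4-one F2. Here the C5 oxygen is an ester oxygen that no longer stabilises positive charge, so the benzylic terminus is the only good site for the solvent and the zwitterion cannot turn into a quinone methide. Irradiation in methanol as in step 6 should give rac-(4S,5R)-2-acetoxy-3,5-bis(4-acetoxyphenyl)-4-(chloromethyl)-4-hydroxy-5-methoxycyclopent-2-en-1-one F3. HCl in methanol (40 °C) would then transesterify the three acetates and convert the freed 2-hydroxy enone (diosphenol) into its methyl enol ether, which is 13.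

2. Step 4. Phenoxide or hydroxide may displace the C6 bromide by addition–elimination, the electron-rich boronic acid may protodeboronate, the pyranone may ring-open in hot aqueous base, or the second coupling at the hindered C3 may stall. The fallback sets out from 4 and comes back at 7. A base-free Stille coupling of 4 with tributyl[4-(tert-butyldimethylsilyloxy)phenyl]stannane (Pd(PPh3)4, CuI, DMF, 80 °C) would give 3,6-bis[4-(tert-butyldimethylsilyloxy)phenyl]-2-(hydroxymethyl)-5-methoxy-4H-pyran-4-one F4. Desilylation with HF·pyridine in THF would then give 7.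

3. Step 3. Electrophilic substitution at the electron-poor C3 may be sluggish, and the hydroxymethyl group may be oxidised or bromine may add across the ring double bonds. The fallback sets out from 3 and comes back at 7, and replaces the C3 halogenation by C–H metalation.
   - Suzuki–Miyaura coupling of 3 with 5 under the conditions of step 4 would give 2-(hydroxymethyl)-6-(4-hydroxyphenyl)-5-methoxy-4H-pyran-4-one F5.
   - Silylation (TBSCl, imidazole, DMF) would give 2-[(tert-butyldimethylsilyloxy)methyl]-6-[4-(tert-butyldimethylsilyloxy)phenyl]-5-methoxy-4H-pyran-4-one F6.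
   - Carbonyl-directed zincation of the remaining ring C–H with (C9H18N)ZnCl·LiCl (2,2,6,6-tetramethylpiperidylzinc chloride–lithium chloride, THF, rt) would give the C3-chlorozinc pyranone F7, used in the same flask.
   - Negishi coupling with tert-butyl(4-iodophenoxy)dimethylsilane (Pd(PPh3)4, THF, 50 °C) would give 2-[(tert-butyldimethylsilyloxy)methyl]-3,6-bis[4-(tert-butyldimethylsilyloxy)phenyl]-5-methoxy-4H-pyran-4-one F8.
   - HF·pyridine would remove the three silyl groups to give 7.

**Further compounds**

F1 | step 6 | 2-(chloromethyl)-5-hydroxy-3,6-bis(4-hydroxyphenyl)-4H-pyran-4-one | Oc1c(-c2ccc(O)cc2)oc(CCl)c(-c2ccc(O)cc2)c1=O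
F2 | step 6 | 5-acetoxy-3,6-bis(4-acetoxyphenyl)-2-(chloromethyl)-4H-pyran-4-one | CC(=O)Oc1c(-c2ccc(OC(C)=O)cc2)oc(CCl)c(-c2ccc(OC(C)=O)cc2)c1=O
F3 | step 6 | rac-(4S,5R)-2-acetoxy-3,5-bis(4-acetoxyphenyl)-4-(chloromethyl)-4-hydroxy-5-methoxycyclopent-2-en-1-one (racemate, one enantiomer drawn) | CC(=O)OC1=C(c2ccc(OC(C)=O)cc2)[C@@](O)(CCl)[C@](OC)(c2ccc(OC(C)=O)cc2)C1=O
F4 | step 4 | 3,6-bis[4-(tert-butyldimethylsilyloxy)phenyl]-2-(hydroxymethyl)-5-methoxy-4H-pyran-4-one | COc1c(-c2ccc(O[Si](C)(C)C(C)(C)C)cc2)oc(CO)c(-c2ccc(O[Si](C)(C)C(C)(C)C)cc2)c1=O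
F5 | step 3 | 2-(hydroxymethyl)-6-(4-hydroxyphenyl)-5-methoxy-4H-pyran-4-one | COc1c(-c2ccc(O)cc2)oc(CO)cc1=O
F6 | step 3 | 2-[(tert-butyldimethylsilyloxy)methyl]-6-[4-(tert-butyldimethylsilyloxy)phenyl]-5-methoxy-4H-pyran-4-one | COc1c(-c2ccc(O[Si](C)(C)C(C)(C)C)cc2)oc(CO[Si](C)(C)C(C)(C)C)cc1=O
F7 | step 3 | {2-[(tert-butyldimethylsilyloxy)methyl]-6-[4-(tert-butyldimethylsilyloxy)phenyl]-5-methoxy-4-oxo-4H-pyran-3-yl}zinc chloride (not isolated) | COc1c(-c2ccc(O[Si](C)(C)C(C)(C)C)cc2)oc(CO[Si](C)(C)C(C)(C)C)c([Zn]Cl)c1=O
F8 | step 3 | 2-[(tert-butyldimethylsilyloxy)methyl]-3,6-bis[4-(tert-butyldimethylsilyloxy)phenyl]-5-methoxy-4H-pyran-4-one | COc1c(-c2ccc(O[Si](C)(C)C(C)(C)C)cc2)oc(CO[Si](C)(C)C(C)(C)C)c(-c2ccc(O[Si](C)(C)C(C)(C)C)cc2)c1=O
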